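Assumptions: natural (R)-(−)-linalool and L-serine-derived methyl (R)-glycidate are purchased at ≥97% ee. Side-chain atoms are numbered C1′–C12′ outward from chroman C2.

## Retrosynthetic overview
1. Target 17 comes from global desilylation of 16. The C6′–C7′ bond is cut (B-alkyl Suzuki) into the homoallyl borane from diene 9 and the (E)-vinyl iodide 15.
2. Iodide 15 (C7′–C12′, carrying C9′) comes from methyl (R)-glycidate 10 by isobutenyl-cuprate opening (C10′–C11′), ester-to-alkyne conversion, and methylalumination/iodination (E-C7′=C8′).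
3. Diene 9 comes from chromanol 6 by silylation, E-selective allylic oxidation of the prenyl terminus (C5′) and methylenation (C6′).
4. The dihydropyran is the only ring formed. It closes 4 → 6 by anodic O1–C8a bond formation followed by reductive loss of MeOH. C2 is the linalool carbinol carbon, and its C–O bond is never broken.
5. Phenol 4 comes from (R)-linalool 3 and bromophenol 2 (C4–C4a, hydroboration/Suzuki). Bromophenol 2 comes from 2-bromo-6-methylanisole 1.

## Route

**Step 1**
Reactants: 1, 2-bromo-6-methylanisole (1-bromo-2-methoxy-3-methylbenzene)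
Product: 2, 3-bromo-4-methoxy-5-methylphenol
Conditions: [Ir(OMe)(cod)]2 (1.5 mol %), dtbpy (3 mol %), B2pin2, THF, 80 °C; then 30% H2O2, aq NaOH, 0 °C (one pot)
Reagents that add atoms: hydrogen peroxide, OO
Why: Sterically controlled Ir-catalysed C–H borylation of a 1,2,3-trisubstituted arene hits only the position para to OMe, and boronate oxidation gives the phenol with the C–Br bond intact.

**Step 2**
Reactants: 3, (R)-(−)-linalool; 2, 3-bromo-4-methoxy-5-methylphenol
Product: 4, (R)-3-(3-hydroxy-3,7-dimethyloct-6-en-1-yl)-4-methoxy-5-methylphenol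
Conditions: 3, 9-BBN (2.2 equiv), THF, 0 °C→rt; then 2, Pd(OAc)2 (3 mol %), SPhos (6 mol %), aq K3PO4 (4 equiv), THF/DMF, 60 °C, Ar; ethanolamine (non-oxidative) work-up
Reagents that add atoms: none (9-BBN supplies only H)
Why: 9-BBN hydroborates the monosubstituted vinyl group anti-Markovnikov and ignores the trisubstituted alkene, and the B-alkyl Suzuki–Miyaura coupling forms C4–C4a without touching the carbinol stereocentre.

**Step 3 (key step)**
Reactants: 4
Product: 6, (R)-2,8-dimethyl-2-(4-methylpent-3-en-1-yl)chroman-6-ol, formed via 5, the (2R)-8a-methoxy-2,8-dimethyl-2-(4-methylpent-3-enyl)-2,3,4,8a-tetrahydrochromen-6-one mixed quinone monoketal (C8a epimers, not isolated)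
Conditions: undivided cell, graphite(+)|Zn(−), n-Bu4NPF6 (0.1 M), 2,6-lutidine (3 equiv), 3 Å MS, MeCN/CH2Cl2 4:1 (0.02 M), 2 mA cm⁻², 2.2 F mol⁻¹, 0 °C; then AcOH (10 equiv), polarity inverted, Zn(+)|graphite(−), 2.5 F mol⁻¹, rt
Reagents that add atoms: none (MeOH is lost)
Why: Proposed new method: two-electron anodic oxidation of the 4-methoxyphenol (about +0.7–0.9 V, more than 1 V below the alkene) gives an O-methyl phenoxenium/quinone oxocarbenium ion, whose ipso carbon (bearing the doubly ortho-flanked, twisted OMe) is captured by the tethered tertiary OH to form O1–C8a and monoketal 5; polarity inversion then delivers 2 e⁻/2 H⁺, and the ketyl expels the exocyclic methoxide rather than the ring alkoxide, because the chromanoxyl radical (ring O lone pair aligned with the π system) is more stabilised than the twisted-OMe phenoxyl, so the ring rearomatises to 6; the net change is a redox-neutral ArO–Me → ArO–tert-alkyl exchange in which C2–O is never cleaved, so linalool's configuration is retained; the closest known reaction types are anodic oxidation of 4-methoxyphenols to quinone monoketals and reduction of quinone monoketals/8a-alkoxychromanones to 4-alkoxyphenols.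

**Step 4**
Reactants: 6
Product: 7, (R)-tert-butyl{[2,8-dimethyl-2-(4-methylpent-3-en-1-yl)chroman-6-yl]oxy}dimethylsilane
Conditions: TBSCl, imidazole, DMF, rt
Reagents that add atoms: TBSCl, CC(C)(C)[Si](C)(C)Cl
Why: Standard phenol silylation masks the oxidation-prone chromanol before the allylic oxidation.

**Step 5**
Reactants: 7
Product: 8, (2E)-5-[(2R)-6-(TBSO)-2,8-dimethylchroman-2-yl]-2-methylpent-2-enal
Conditions: SeO2 (0.5 equiv), t-BuOOH (decane, 3 equiv), CH2Cl2, 0 °C→rt; the crude alcohol/aldehyde mixture is then treated with MnO2, CH2Cl2, rt (telescoped)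
Reagents that add atoms: selenium dioxide, O=[Se]=O; tert-butyl hydroperoxide, CC(C)(C)OO
Why: Riley/Sharpless allylic oxidation (ene reaction then [2,3]-shift) functionalises only the (E)-methyl of the single prenyl group, which fixes E-C3′=C4′, and MnO2 converges the mixture on the enal.

**Step 6**
Reactants: 8
Product: 9, (R)-tert-butyl({2,8-dimethyl-2-[(3E)-4-methylhexa-3,5-dien-1-yl]chroman-6-yl}oxy)dimethylsilane
Conditions: Ph3PCH3Br, KHMDS, THF, −78→0 °C
Reagents that add atoms: methyltriphenylphosphonium bromide, C[P+](c1ccccc1)(c1ccccc1)c1ccccc1.[Br-]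
Why: Wittig methylenation installs C6′ without disturbing the E-trisubstituted alkene or the silyl ether.

**Step 7**
Reactants: 10, methyl (R)-glycidate; 11, 2-methylprop-1-enylmagnesium bromide
Product: 12, methyl (2R)-2-hydroxy-5-methylhex-4-enoate
Conditions: 11 (2.2 equiv), CuI (1.1 equiv), THF/Me2S, −40 °C; then 10, −78→−30 °C
Reagents that add atoms: none beyond the reactants
Why: The magnesiocuprate opens the glycidic ester (SN2) at the terminal CH2 only, so the purchased C–O stereocentre (future C9′, R) is untouched and the ester survives at low temperature.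

**Step 8**
Reactants: 12
Product: 13, methyl (2R)-2-(TBSO)-5-methylhex-4-enoate
Conditions: TBSCl, imidazole, DMF, rt
Reagents that add atoms: TBSCl, CC(C)(C)[Si](C)(C)Cl
Why: Routine silylation blocks the α-hydroxyl for the aldehyde and alane chemistry that follows.

**Step 9**
Reactants: 13
Product: 14, tert-butyl(dimethyl){[(3R)-6-methylhept-5-en-1-yn-3-yl]oxy}silane
Conditions: DIBAL-H (1.1 equiv), CH2Cl2, −78 °C; MeOH quench; then K2CO3, dimethyl (1-diazo-2-oxopropyl)phosphonate, MeOH, →rt (one pot)
Reagents that add atoms: Ohira–Bestmann reagent, COP(=O)(OC)C(=[N+]=[N-])C(C)=O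
Why: Partial ester reduction followed by Seyferth–Gilbert (Ohira–Bestmann) homologation gives the terminal alkyne (C8′≡C7′), and α-silyloxy aldehydes pass through these mild conditions without epimerisation.

**Step 10**
Reactants: 14
Product: 15, tert-butyl{[(1E,3R)-1-iodo-2,6-dimethylhepta-1,5-dien-3-yl]oxy}dimethylsilane
Conditions: AlMe3 (3 equiv), Cp2ZrCl2 (0.5 equiv), CH2Cl2, 0 °C→rt; then I2, THF, −30 °C
Reagents that add atoms: trimethylaluminium, C[Al](C)C; iodine, II
Why: Negishi Zr-catalysed syn-methylalumination places Me on C8′ and Al (then I, with retention) on C7′ trans to C9′, giving the E-iodide; the trisubstituted alkene is inert.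

**Step 11**
Reactants: 9; 15
Product: 16, the bis-TBS ether of the target: tert-butyl({(2R)-2-[(3E,7E,9R)-9-(TBSO)-4,8,12-trimethyltrideca-3,7,11-trien-1-yl]-2,8-dimethylchroman-6-yl}oxy)dimethylsilane
Conditions: 9, 9-BBN (1.1 equiv), THF, 0 °C→rt; then 15, Pd(dppf)Cl2·CH2Cl2 (5 mol %), AsPh3, aq K3PO4, THF/DMF, rt
Reagents that add atoms: none
Why: 9-BBN monohydroborates the vinyl terminus of the 1,3-diene to the homoallyl borane, and the stereoretentive B-alkyl Suzuki–Miyaura coupling forms C6′–C7′; any base-induced loss of the aryl TBS group is harmless because step 12 removes it.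

**Step 12**
Reactants: 16
Product: 17, sargachromanol C, (2R)-2-[(3E,7E,9R)-9-hydroxy-4,8,12-trimethyltrideca-3,7,11-trien-1-yl]-2,8-dimethylchroman-6-ol
Conditions: TBAF (3 equiv), AcOH (1 equiv), THF, 0 °C→rt, Ar
Reagents that add atoms: none
Why: Fluoride desilylation cleaves both Si–O bonds without touching either stereocentre or the alkenes.

## Compound list
1 | 2-bromo-6-methylanisole | COc1c(C)cccc1Br | starting material
2 | 3-bromo-4-methoxy-5-methylphenol | COc1c(C)cc(O)cc1Br | intermediate
3 | (R)-(−)-linalool | C=C[C@](C)(O)CCC=C(C)C | starting material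
4 | (R)-3-(3-hydroxy-3,7-dimethyloct-6-enyl)-4-methoxy-5-methylphenol | COc1c(C)cc(O)cc1CC[C@](C)(O)CCC=C(C)C | intermediate
5 | (2R)-8a-methoxy mixed quinone monoketal (C8a epimers) | COC12O[C@](C)(CCC=C(C)C)CCC1=CC(=O)C=C2C | intermediate (not isolated)
6 | (R)-2,8-dimethyl-2-(4-methylpent-3-enyl)chroman-6-ol | CC(C)=CCC[C@]1(C)CCc2cc(O)cc(C)c2O1 | intermediate
7 | TBS ether of 6 | CC(C)=CCC[C@]1(C)CCc2cc(O[Si](C)(C)C(C)(C)C)cc(C)c2O1 | intermediate
8 | (E)-enal | O=C/C(C)=C/CC[C@]1(C)CCc2cc(O[Si](C)(C)C(C)(C)C)cc(C)c2O1 | intermediate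
9 | (E)-diene | C=C/C(C)=C/CC[C@]1(C)CCc2cc(O[Si](C)(C)C(C)(C)C)cc(C)c2O1 | intermediate
10 | methyl (R)-glycidate | COC(=O)[C@H]1CO1 | starting material
11 | 2-methylprop-1-enylmagnesium bromide | CC(C)=C[Mg]Br | starting material
12 | methyl (2R)-2-hydroxy-5-methylhex-4-enoate | CC(C)=CC[C@@H](O)C(=O)OC | intermediate
13 | methyl (2R)-2-(TBSO)-5-methylhex-4-enoate | CC(C)=CC[C@@H](O[Si](C)(C)C(C)(C)C)C(=O)OC | intermediate
14 | (3R)-3-(TBSO)-6-methylhept-5-en-1-yne | CC(C)=CC[C@@H](O[Si](C)(C)C(C)(C)C)C#C | intermediate
15 | (1E,3R)-1-iodo-2,6-dimethylhepta-1,5-dien-3-yl TBS ether | CC(C)=CC[C@@H](O[Si](C)(C)C(C)(C)C)/C(C)=C/I | intermediate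
16 | bis-TBS sargachromanol C | CC(C)=CC[C@@H](O[Si](C)(C)C(C)(C)C)/C(C)=C/CC/C(C)=C/CC[C@]1(C)CCc2cc(O[Si](C)(C)C(C)(C)C)cc(C)c2O1 | intermediate
17 | sargachromanol C | CC(C)=CC[C@@H](O)/C(C)=C/CC/C(C)=C/CC[C@]1(C)CCc2cc(O)cc(C)c2O1 | target

## Step count
- Total steps: 12.
- Longest linear sequence: 8 (steps 1–6, 11, 12). The tail branch runs through steps 7–10.

## Steps most likely to fail
1. **Step 3 (new electrochemical ether exchange).** The risks are phenoxyl dimerisation, hydrolysis to the quinone, or ring-opening during the reduction stage.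
   - Fallback (known chemistry): borylate/oxidise 3-bromo-2-chlorotoluene to 3-bromo-4-chloro-5-methylphenol and protect it as the TBS ether.
   - Run the linalool B-alkyl Suzuki chemoselectively at C–Br.
   - Close the ring by Pd-catalysed intramolecular C–O coupling of the tertiary alcohol with the aryl chloride (bulky di-tert-butyl biaryl phosphine, Cs2CO3, toluene). C2–O again stays intact, and the product is 7 directly.
2. **Step 2 (B-alkyl Suzuki).** The partners are a γ-hydroxyalkyl borane and a hindered, electron-rich, unprotected bromophenol.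
   - Fallback: Heck arylation of the linalool vinyl group with 2 to give the (E)-styrenyl tertiary carbinol.
   - Follow with diimide reduction (TsNHNH2/NaOAc), which saturates the disubstituted alkene and spares the trisubstituted one.
3. **Step 11 (diene monohydroboration/sp³–sp² Suzuki).** The risks are over-hydroboration or 1,4-hydroboration and slow transmetalation.
   - Fallback: reduce 8 to the allylic alcohol, convert it to the bromide, and alkylate with dilithioacetate to give the C5′–C6′ homologated acid.
   - Form the N-hydroxyphthalimide ester and join it to 15 by Ni-electrocatalytic decarboxylative alkenylation.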